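## The problem

Compound 27 is a linear trimer of butyrylphloroglucinol units. The central ring B carries its butyryl group at C1, hydroxyls at C2, C4 and C6, and CH2 bridges at C3 (to ring A) and C5 (to ring C). There is no stereocentre, so the whole difficulty is constitutional: every ring position is substituted, and nine oxygens must end up as seven OH and two OMe groups. The outer rings are isomers that differ only in where the OMe sits. In ring A it is at C4, para to the bridge and between the C-methyl (C3) and the butyryl group (C5). In ring C it is at C6, ortho to the bridge and para to the butyryl group at C3. The electron-rich diarylmethane bridges can cleave or scramble by retro-Friedel–Crafts reaction in strong acid, and the free polyphenol is sensitive to air and base. The OMe of ring A lies ortho to a ketone, where chelating Lewis acids would remove it. The phenols must therefore stay masked to the end, and the late steps must be mild. The feature that makes the key step possible is in ring A. C4–C5 (oxygen next to acyl) maps onto an acylalkyne whose β-carbon carries a halogen as a stand-in for OMe. C6–C1–C2–C3 (OH, bridge, OH, methyl) is the chain C1–C4 of methyl 3-oxopentanoate 13 benzylated at C2. Ring A can thus be closed by a [4+2] addition onto a bridge that is already in place.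

## Retrosynthesis

**27 from 26.** The seven O–benzyl bonds are cut last. Benzyl ethers for the phenols and methyl ethers only where the target has them allow one neutral hydrogenolysis at the end. Acid-labile or Lewis-acid-labile masks would endanger the bridges and the ring A OMe. The forward step must not reduce three aryl ketones.

**26 from 25.** The two aryl–acyl bonds on rings B and C are cut. These ketones are enolisable and electrophilic and would not survive the aryllithium and amide-base steps earlier in the route, so they are introduced late. In 25 each of rings B and C has exactly one free position and ring A has none, so no regiochemical choice arises. The forward reaction must acylate without cleaving benzyl ethers or bridges.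

**25 from 24 from 23.** The C4–OMe bond of ring A is traced back to C4–Br, and the two ring A benzyl ethers to the free resorcinol 23. A halogen is the one oxygen surrogate that the alkyne can carry through the cycloaddition and that stays distinct from the two new phenols. Benzylating first means methoxide can enter only at the carbon that bore bromine. The forward exchange has to work at a carbon flanked by methyl and acyl.

**23 from 18 and 21 (key disconnection).** The C3–C4 and C5–C6 bonds of ring A are cut. The neighbouring option is to cut the A–B bridge and attach a ready-made ring A. Against that, the cycloaddition builds ring A on the bridge from a six-carbon ynone and an acyclic diene, and it delivers the butyryl group, the methyl group and the marker for OMe in their final positions in one step. Diene 18 and ynone 21 are far simpler than 23. The forward reaction must give a single orientation and tolerate substituents at C2 and C4 of the diene.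

**21 from 20 from 19.** The C–Br bond and the carbonyl oxidation level are removed, leading to commercial racemic hex-1-yn-3-ol 19.

**18 from 16 from 15.** The two O–Si bonds are cut, giving β-keto ester 15. The two-stage silylation is the standard entry to such dienes and asks only that nothing else in 15 is acidic enough to compete. This is a further reason for keeping rings B and C free of ketones.

**15 from 12 and 13.** The bond between the ring B benzylic carbon and C2 of 13 is cut. Enolate alkylation by the benzylic bromide 14, made from alcohol 12 and used at once, is preferred to an acid-catalysed benzylation because base keeps the free ring positions of 14 from attacking its own benzylic carbon.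

**12 from 9.** The ring B–CH2OH bond is cut back to the aryl bromide 9, through aryllithium 10 and aldehyde 11. The bromine defines the position, which electrophilic formylation could not do in the presence of the equally activated free position of ring C.

**9 from 8 from 6 and 4.** The bond between ring B and the bridging carbon is cut, with the bridge oxidised to a carbinol. Addition of aryllithium 7 to aldehyde 4 joins the rings at positions fixed by a bromine and a formyl group. Acid-catalysed benzylation would have to choose among several nearly equivalent ring positions. Ionic hydrogenation of 8 then gives the CH2 bridge.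

**6 from 5; 4 from 3 from 2 from 1.** Dibromination of 5 marks both bridge positions of ring B. For ring C, the formyl carbon of 2 becomes the bridge carbon. The order of O-alkylation (the two accessible hydroxyls benzylated first, the chelated hydroxyl next to the methyl group methylated last) places OMe between methyl and bridge.

## Roads not taken

**Alternative 1: ring B by convergent benzannulation.** The cut goes through ring B, between C2–C3 and C4–C5. Heating the cyclobutenone A2 (ring C arylmethyl on C2, benzyloxy on C3) with the siloxyalkyne A3 (ring A arylmethyl) would open the four-membered ring to a vinylketene. This adds to the ynol ether, the new cyclobutenone opens, and a 6π electrocyclisation closes ring B as the phenol A1. This is the most convergent plan: ring B is created while two complete halves are united, and no halogen-to-methoxy exchange is needed. In both respects it is better than the chosen route. Against it stand the partners. A2 needs C-benzylation of an alkoxycyclobutenone with a very labile trialkoxybenzyl electrophile. A3 needs an ester-to-ynolate homologation beside an electron-rich arene. The ketene carbon that must enter the [2+2] step is fully substituted. A1 also arrives with three differently masked oxygens on ring B that the target does not need, and with all three rings still lacking their butyryl groups. The chosen plan has two late acylations instead of three, uses a β-keto ester and a two-step ynone as partners, and forms ring A's ketone in the ring-forming step.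

**Alternative 2: ring B by [3+3] cyclocondensation.** Ring B is cut at C3–C4 and C6–C1. The bis(silyloxy)diene A5 (ring A arylmethyl at its terminus) and the substituted malonyl dichloride A6 would condense under a silyl triflate Lewis acid to the phloroglucinol ester A4. The merit is that the central ring with both bridges and all three oxygens forms in one step from two halves. The weak points are mechanistic and strategic. After the first C-acylation the second acid chloride can close through the enol oxygen to a pyranone instead of through carbon. A6 can also lose HCl to an acylketene. A4 carries CO2Me where butyryl is needed, and converting a doubly ortho-substituted benzoate into a propyl ketone costs protection and a hindered organometallic addition. The outer rings again need late acylation. In convergence this road equals alternative 1 and beats the chosen one. The chosen plan avoids the C/O ambiguity and the ester-to-ketone detour.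

**Alternative 3: ring C by benzannulation with a methoxyalkyne.** Ring C is cut at C4–C5 and C6–C1. The cyclobutenone A8, which carries the ring A–ring B arylmethyl group, would react with 1-methoxyprop-1-yne A9 to give the phenol A7. Its strength is that the alkyne places OMe next to the methyl group and next to the bridge with full regiocontrol. The chosen route has to secure this relationship by a selective phenol alkylation (step 2), so alternative 3 is better here. Its weakness is that A8 is an elaborate, late cyclobutenone containing the whole A–B part, with ring A made classically beforehand. A9 is a volatile special reagent, and all three rings of A7 still await butyrylation. The chosen plan keeps ring C to three classical steps and puts the ring-forming chemistry on ring A, where it also installs a ketone.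

Key step: step 13

Remark: 1,3,5-tris(benzyloxy)benzene 5 (the tribenzyl ether of phloroglucinol) is taken as a purchased compound.
Remark: 8, 15, 19, 20 and 22 are racemic or stereoisomer mixtures whose stereocentres are destroyed later; the fully substituted enol ether bond of 16 and the ketene acetal bond of 17 and 18 are expected as E/Z mixtures that converge in step 13, so only the C3=C4 bond of the diene carries a descriptor.
Remark: Ar* denotes the protected ring B–ring C unit, 2,4,6-tris(benzyloxy)-3-{[4,6-bis(benzyloxy)-2-methoxy-3-methylphenyl]methyl}phenyl.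

## Route

Step 1
Reactants: 1 2-methylbenzene-1,3,5-triol
Product: 2 2,4,6-trihydroxy-3-methylbenzaldehyde
Conditions: POCl3, DMF, EtOAc, 0 °C → rt; then H2O, 70 °C
Reagents that add atoms: N,N-dimethylformamide CN(C)C=O; water O
Why: Vilsmeier–Haack formylation of a phloroglucinol; the two free ring positions of 1 are equivalent, so a single aldehyde forms, and the formyl group deactivates the ring against a second substitution.

Step 2
Reactants: 2 2,4,6-trihydroxy-3-methylbenzaldehyde
Product: 3 4,6-bis(benzyloxy)-2-hydroxy-3-methylbenzaldehyde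
Conditions: BnBr (2.1 equiv), K2CO3, DMF, 0 °C → rt
Reagents that add atoms: benzyl bromide BrCc1ccccc1
Why: Williamson etherification under weak base; the 4-OH para to the formyl group is the most acidic and not hydrogen-bonded, the 6-OH follows, and the 2-OH, chelated to the aldehyde and buttressed by the methyl group, should remain free, as is established for partial alkylation of 3-methyl-2,4,6-trihydroxyphenyl carbonyl compounds.

Step 3
Reactants: 3 4,6-bis(benzyloxy)-2-hydroxy-3-methylbenzaldehyde
Product: 4 4,6-bis(benzyloxy)-2-methoxy-3-methylbenzaldehyde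
Conditions: MeI, K2CO3, DMF, 40 °C
Reagents that add atoms: iodomethane CI
Why: O-Methylation of the remaining chelated phenol (Williamson); this fixes OMe next to the C-methyl group and next to the carbon that becomes the ring B–ring C bridge.

Step 4
Reactants: 5 1,3,5-tris(benzyloxy)benzene
Product: 6 1,3,5-tris(benzyloxy)-2,4-dibromobenzene
Conditions: NBS (2.05 equiv), CH2Cl2, −20 → 0 °C
Reagents that add atoms: N-bromosuccinimide O=C1CCC(=O)N1Br
Why: Electrophilic aromatic bromination of a 1,3,5-trialkoxybenzene stops at the dibromide with two equivalents; the bromines mark the two bridge positions of ring B and leave the future butyryl site as CH.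

Step 5
Reactants: 6 1,3,5-tris(benzyloxy)-2,4-dibromobenzene; 4 4,6-bis(benzyloxy)-2-methoxy-3-methylbenzaldehyde
Product: 8 [4,6-bis(benzyloxy)-2-methoxy-3-methylphenyl][2,4,6-tris(benzyloxy)-3-bromophenyl]methanol (racemic), via aryllithium 7 (not isolated)
Conditions: n-BuLi (1.0 equiv), THF, −78 °C; then 4, −78 → −40 °C; H2O
Reagents that add atoms: none
Why: Bromine–lithium exchange at −78 °C outruns deprotonation of the benzyl ethers, and one equivalent exchanges only one bromine because a second exchange would give a dianion; 1,2-addition of the aryllithium to the aldehyde joins rings B and C at positions fixed by bromine and formyl group, and the racemic carbinol centre is removed in step 6.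

Step 6
Reactants: 8 [4,6-bis(benzyloxy)-2-methoxy-3-methylphenyl][2,4,6-tris(benzyloxy)-3-bromophenyl]methanol
Product: 9 1,3,5-tris(benzyloxy)-2-{[4,6-bis(benzyloxy)-2-methoxy-3-methylphenyl]methyl}-4-bromobenzene
Conditions: Et3SiH, CF3CO2H, CH2Cl2, −20 → 0 °C
Reagents that add atoms: none
Why: Ionic hydrogenation; the doubly benzylic alcohol ionises to a cation stabilised by six ortho/para alkoxy groups and is trapped by hydride from the silane, while aryl bromide and benzyl ethers are untouched at low temperature.

Step 7
Reactants: 9 1,3,5-tris(benzyloxy)-2-{[4,6-bis(benzyloxy)-2-methoxy-3-methylphenyl]methyl}-4-bromobenzene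
Product: 12 Ar*–CH2OH, (2,4,6-tris(benzyloxy)-3-{[4,6-bis(benzyloxy)-2-methoxy-3-methylphenyl]methyl}phenyl)methanol, via aryllithium 10 (not isolated), via aldehyde 11 (not isolated)
Conditions: n-BuLi, THF, −78 °C; DMF, −78 → 0 °C; then MeOH, NaBH4, 0 °C
Reagents that add atoms: N,N-dimethylformamide CN(C)C=O
Why: A second bromine–lithium exchange and formylation with DMF place one carbon at the remaining bridge position of ring B; reducing the hindered aldehyde with NaBH4 in the same flask gives the benzylic alcohol directly.

Step 8
Reactants: 12 Ar*–CH2OH; 13 methyl 3-oxopentanoate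
Product: 15 methyl 2-(Ar*-methyl)-3-oxopentanoate (racemic), via benzylic bromide 14 (not isolated)
Conditions: PBr3, pyridine (cat.), Et2O, −10 °C; cold solution added at once to 13 (3 equiv) + NaH, THF–DMF, 0 °C → rt
Reagents that add atoms: none
Why: Conversion of the benzylic alcohol into the bromide and C-alkylation of the sodium enolate of the β-keto ester (acetoacetic ester alkylation); the trialkoxybenzyl bromide is too labile to store and is used immediately, excess enolate suppresses dialkylation, and the new racemic centre is lost on enolisation.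

Step 9
Reactants: 15 methyl 2-(Ar*-methyl)-3-oxopentanoate
Product: 16 methyl 2-(Ar*-methyl)-3-(trimethylsilyloxy)pent-2-enoate
Conditions: Me3SiCl, Et3N, toluene, rt, 72 h
Reagents that add atoms: chlorotrimethylsilane C[Si](C)(C)Cl
Why: Soft enolisation and O-silylation of the β-keto ester, the first stage of the standard two-stage preparation of 1,3-bis(silyloxy)dienes.

Step 10
Reactants: 16 methyl 2-(Ar*-methyl)-3-(trimethylsilyloxy)pent-2-enoate
Product: 18 (3Z)-1-methoxy-2-(Ar*-methyl)-1,3-bis(trimethylsilyloxy)penta-1,3-diene, via lithium dienolate 17 (not isolated)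
Conditions: LiN(i-Pr)2 (1.5 equiv), THF, −78 °C; Me3SiCl, −78 °C → rt; used crude
Reagents that add atoms: chlorotrimethylsilane C[Si](C)(C)Cl
Why: γ-Deprotonation of the β-silyloxy enoate and O-silylation of the ester dienolate give the diene; allylic strain against the substituted C2 should place the C4 methyl group trans to C2 (3Z), the geometry in which the s-cis conformer is accessible, and no other C–H in 16 is comparably acidic.

Step 11
Reactants: 19 hex-1-yn-3-ol (racemic)
Product: 20 1-bromohex-1-yn-3-ol (racemic)
Conditions: NBS, AgNO3 (cat.), acetone, rt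
Reagents that add atoms: N-bromosuccinimide O=C1CCC(=O)N1Br
Why: Silver-catalysed electrophilic bromination of a terminal alkyne; the secondary alcohol is untouched.

Step 12
Reactants: 20 1-bromohex-1-yn-3-ol
Product: 21 1-bromohex-1-yn-3-one
Conditions: Dess–Martin periodinane, CH2Cl2, 0 °C → rt
Reagents that add atoms: none
Why: Dess–Martin oxidation of a propargylic alcohol under neutral conditions leaves the C–Br bond intact; the volatile, electrophilic ynone is kept and used as a solution.

Step 13
Reactants: 18 (3Z)-1-methoxy-2-(Ar*-methyl)-1,3-bis(trimethylsilyloxy)penta-1,3-diene; 21 1-bromohex-1-yn-3-one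
Product: 23 1-[2-bromo-4,6-dihydroxy-3-methyl-5-(Ar*-methyl)phenyl]butan-1-one, via cycloadduct 22 (not isolated)
Conditions: 21 (1.5 equiv), toluene, rt → 50 °C; then CF3CO2H, CH2Cl2, 0 °C; aq NaHCO3
Reagents that add atoms: none
Why: Diels–Alder cycloaddition of a 1-alkoxy-1,3-bis(silyloxy)diene with an acetylenic ketone followed by aromatisation is the known route from such dienes to acylresorcinols, applied here to a bromoalkynyl ketone and a 2,4-disubstituted diene. The HOMO of 18 is largest at diene C4 (the CH–CH3 terminus) and the LUMO of 21 at the bromine-bearing β-carbon, so C4 bonds to C–Br and the ketene acetal carbon C1 to the α-carbon in a concerted, asynchronous [4+2]; a stepwise Mukaiyama–Michael path through a zwitterion would give the same connectivity. Ring A closes as a six-membered carbocycle in this cycloaddition, which forms the C3–C4 and C5–C6 bonds in ring A numbering. Cycloadduct 22 has two stereocentres, the mixed ketal carbon and the CH–CH3 carbon; neither needs control, because acid ionises the silyl methyl ketal, methanol is lost, the ring hydrogen is removed and the silyl ethers are cleaved to give the resorcinol. Bromine sits on a carbon without hydrogen and cannot be eliminated, so it survives as the marker of the future OMe between the C-methyl and the butyryl group. The one selectivity needed is the mutual orientation of the partners; it is secured by matching the most nucleophilic diene terminus with the β-carbon of the ynone, and the linear dienophile tolerates the substituents at C2 and C4 of the diene. Benzyl ethers and the free positions of rings B and C are inert to the neutral heating and the brief acid treatment.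

Step 14
Reactants: 23 1-[2-bromo-4,6-dihydroxy-3-methyl-5-(Ar*-methyl)phenyl]butan-1-one
Product: 24 1-[4,6-bis(benzyloxy)-2-bromo-3-methyl-5-(Ar*-methyl)phenyl]butan-1-one
Conditions: BnBr, K2CO3, n-Bu4NI (cat.), DMF, 60 °C
Reagents that add atoms: benzyl bromide BrCc1ccccc1
Why: Williamson benzylation of both ring A phenols (the chelated one needs warming and iodide catalysis); masking them keeps the later acylation from going to oxygen and makes the substrate of the copper step non-acidic.

Step 15
Reactants: 24 1-[4,6-bis(benzyloxy)-2-bromo-3-methyl-5-(Ar*-methyl)phenyl]butan-1-one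
Product: 25 1-[4,6-bis(benzyloxy)-2-methoxy-3-methyl-5-(Ar*-methyl)phenyl]butan-1-one
Conditions: NaOMe (5 equiv), CuBr (0.2 equiv), DMF–MeOH, 110 °C, Ar
Reagents that add atoms: sodium methoxide [Na+].[O-]C
Why: Ullmann-type copper-catalysed methoxylation of an aryl bromide; the ortho ketone assists the substitution, and because every phenol is benzylated the new oxygen can only be a methyl ether at the carbon that carried bromine.

Step 16
Reactants: 25 1-[4,6-bis(benzyloxy)-2-methoxy-3-methyl-5-(Ar*-methyl)phenyl]butan-1-one
Product: 26 hepta-O-benzyl ether of the target, carrying butanoyl groups on all three rings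
Conditions: n-PrCO2H (4 equiv), (CF3CO)2O (4 equiv), CH2Cl2, 0 °C → rt
Reagents that add atoms: butanoic acid CCCC(=O)O
Why: Friedel–Crafts acylation with the mixed butanoic trifluoroacetic anhydride, which acylates 1,3,5-trialkoxybenzenes without a metal Lewis acid; rings B and C each have exactly one free position (ortho, ortho and para to oxygen) and ring A has none, so both ketones enter without a regiochemical choice and the OMe ortho to the ring A ketone is never exposed to a chelating Lewis acid.

Step 17
Reactants: 26 hepta-O-benzyl ether of the target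
Product: 27 1-[3-[(3-butanoyl-2,6-dihydroxy-4-methoxy-5-methylphenyl)methyl]-5-[(3-butanoyl-2,4-dihydroxy-6-methoxy-5-methylphenyl)methyl]-2,4,6-trihydroxyphenyl]butan-1-one
Conditions: H2 (1 atm), 10% Pd/C, EtOAc–MeOH, rt
Reagents that add atoms: none
Why: Hydrogenolysis of the seven benzyl ethers; the ortho-hydroxyaryl ketones that emerge are hydrogen-bonded and resist reduction under these mild conditions, and the methyl ethers and CH2 bridges are inert.

## Compound list

1 | 2-methylbenzene-1,3,5-triol | Cc1c(O)cc(O)cc1O | starting material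
2 | 2,4,6-trihydroxy-3-methylbenzaldehyde | Cc1c(O)cc(O)c(C=O)c1O | intermediate
3 | 4,6-bis(benzyloxy)-2-hydroxy-3-methylbenzaldehyde | Cc1c(OCc2ccccc2)cc(OCc2ccccc2)c(C=O)c1O | intermediate
4 | 4,6-bis(benzyloxy)-2-methoxy-3-methylbenzaldehyde | COc1c(C)c(OCc2ccccc2)cc(OCc2ccccc2)c1C=O | intermediate
5 | 1,3,5-tris(benzyloxy)benzene | c1ccc(COc2cc(OCc3ccccc3)cc(OCc3ccccc3)c2)cc1 | starting material
6 | 1,3,5-tris(benzyloxy)-2,4-dibromobenzene | Brc1c(OCc2ccccc2)cc(OCc2ccccc2)c(Br)c1OCc1ccccc1 | intermediate
7 | [2,4,6-tris(benzyloxy)-3-bromophenyl]lithium | [Li]c1c(OCc2ccccc2)cc(OCc2ccccc2)c(Br)c1OCc1ccccc1 | intermediate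
8 | [4,6-bis(benzyloxy)-2-methoxy-3-methylphenyl][2,4,6-tris(benzyloxy)-3-bromophenyl]methanol (racemic) | Brc1c(OCc2ccccc2)cc(OCc2ccccc2)c(C(O)c2c(OCc3ccccc3)cc(OCc3ccccc3)c(C)c2OC)c1OCc1ccccc1 | intermediate
9 | 1,3,5-tris(benzyloxy)-2-{[4,6-bis(benzyloxy)-2-methoxy-3-methylphenyl]methyl}-4-bromobenzene | Brc1c(OCc2ccccc2)cc(OCc2ccccc2)c(Cc2c(OCc3ccccc3)cc(OCc3ccccc3)c(C)c2OC)c1OCc1ccccc1 | intermediate
10 | Ar*–Li, (2,4,6-tris(benzyloxy)-3-{[4,6-bis(benzyloxy)-2-methoxy-3-methylphenyl]methyl}phenyl)lithium | [Li]c1c(OCc2ccccc2)cc(OCc2ccccc2)c(Cc2c(OCc3ccccc3)cc(OCc3ccccc3)c(C)c2OC)c1OCc1ccccc1 | intermediate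
11 | Ar*–CHO, 2,4,6-tris(benzyloxy)-3-{[4,6-bis(benzyloxy)-2-methoxy-3-methylphenyl]methyl}benzaldehyde | O=Cc1c(OCc2ccccc2)cc(OCc2ccccc2)c(Cc2c(OCc3ccccc3)cc(OCc3ccccc3)c(C)c2OC)c1OCc1ccccc1 | intermediate
12 | Ar*–CH2OH, (2,4,6-tris(benzyloxy)-3-{[4,6-bis(benzyloxy)-2-methoxy-3-methylphenyl]methyl}phenyl)methanol | OCc1c(OCc2ccccc2)cc(OCc2ccccc2)c(Cc2c(OCc3ccccc3)cc(OCc3ccccc3)c(C)c2OC)c1OCc1ccccc1 | intermediate
13 | methyl 3-oxopentanoate | CCC(=O)CC(=O)OC | starting material
14 | Ar*–CH2Br, 1,3,5-tris(benzyloxy)-2-{[4,6-bis(benzyloxy)-2-methoxy-3-methylphenyl]methyl}-4-(bromomethyl)benzene | BrCc1c(OCc2ccccc2)cc(OCc2ccccc2)c(Cc2c(OCc3ccccc3)cc(OCc3ccccc3)c(C)c2OC)c1OCc1ccccc1 | intermediate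
15 | methyl 2-(Ar*-methyl)-3-oxopentanoate (racemic) | CCC(=O)C(Cc1c(OCc2ccccc2)cc(OCc2ccccc2)c(Cc2c(OCc3ccccc3)cc(OCc3ccccc3)c(C)c2OC)c1OCc1ccccc1)C(=O)OC | intermediate
16 | methyl 2-(Ar*-methyl)-3-(trimethylsilyloxy)pent-2-enoate (E/Z mixture) | CCC(O[Si](C)(C)C)=C(Cc1c(OCc2ccccc2)cc(OCc2ccccc2)c(Cc2c(OCc3ccccc3)cc(OCc3ccccc3)c(C)c2OC)c1OCc1ccccc1)C(=O)OC | intermediate
17 | lithium dienolate of 16, lithium (3Z)-1-methoxy-2-(Ar*-methyl)-3-(trimethylsilyloxy)penta-1,3-dien-1-olate | COC(O[Li])=C(Cc1c(OCc2ccccc2)cc(OCc2ccccc2)c(Cc2c(OCc3ccccc3)cc(OCc3ccccc3)c(C)c2OC)c1OCc1ccccc1)/C(O[Si](C)(C)C)=C/C | intermediate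
18 | (3Z)-1-methoxy-2-(Ar*-methyl)-1,3-bis(trimethylsilyloxy)penta-1,3-diene | COC(O[Si](C)(C)C)=C(Cc1c(OCc2ccccc2)cc(OCc2ccccc2)c(Cc2c(OCc3ccccc3)cc(OCc3ccccc3)c(C)c2OC)c1OCc1ccccc1)/C(O[Si](C)(C)C)=C/C | intermediate
19 | hex-1-yn-3-ol (racemic) | CCCC(O)C#C | starting material
20 | 1-bromohex-1-yn-3-ol (racemic) | CCCC(O)C#CBr | intermediate
21 | 1-bromohex-1-yn-3-one | CCCC(=O)C#CBr | intermediate
22 | 1-[2-bromo-6-methoxy-3-methyl-5-(Ar*-methyl)-4,6-bis(trimethylsilyloxy)cyclohexa-1,4-dien-1-yl]butan-1-one (diastereomer mixture) | CCCC(=O)C1=C(Br)C(C)C(O[Si](C)(C)C)=C(Cc2c(OCc3ccccc3)cc(OCc3ccccc3)c(Cc3c(OCc4ccccc4)cc(OCc4ccccc4)c(C)c3OC)c2OCc2ccccc2)C1(OC)O[Si](C)(C)C | intermediate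
23 | 1-[2-bromo-4,6-dihydroxy-3-methyl-5-(Ar*-methyl)phenyl]butan-1-one | CCCC(=O)c1c(Br)c(C)c(O)c(Cc2c(OCc3ccccc3)cc(OCc3ccccc3)c(Cc3c(OCc4ccccc4)cc(OCc4ccccc4)c(C)c3OC)c2OCc2ccccc2)c1O | intermediate
24 | 1-[4,6-bis(benzyloxy)-2-bromo-3-methyl-5-(Ar*-methyl)phenyl]butan-1-one | CCCC(=O)c1c(Br)c(C)c(OCc2ccccc2)c(Cc2c(OCc3ccccc3)cc(OCc3ccccc3)c(Cc3c(OCc4ccccc4)cc(OCc4ccccc4)c(C)c3OC)c2OCc2ccccc2)c1OCc1ccccc1 | intermediate
25 | 1-[4,6-bis(benzyloxy)-2-methoxy-3-methyl-5-(Ar*-methyl)phenyl]butan-1-one | CCCC(=O)c1c(OC)c(C)c(OCc2ccccc2)c(Cc2c(OCc3ccccc3)cc(OCc3ccccc3)c(Cc3c(OCc4ccccc4)cc(OCc4ccccc4)c(C)c3OC)c2OCc2ccccc2)c1OCc1ccccc1 | intermediate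
26 | hepta-O-benzyl ether of the target (all seven phenols of 27 as benzyl ethers) | CCCC(=O)c1c(OC)c(C)c(OCc2ccccc2)c(Cc2c(OCc3ccccc3)c(C(=O)CCC)c(OCc3ccccc3)c(Cc3c(OCc4ccccc4)c(C(=O)CCC)c(OCc4ccccc4)c(C)c3OC)c2OCc2ccccc2)c1OCc1ccccc1 | intermediate
27 | 1-[3-[(3-butanoyl-2,6-dihydroxy-4-methoxy-5-methylphenyl)methyl]-5-[(3-butanoyl-2,4-dihydroxy-6-methoxy-5-methylphenyl)methyl]-2,4,6-trihydroxyphenyl]butan-1-one | CCCC(=O)c1c(O)c(Cc2c(O)c(C)c(OC)c(C(=O)CCC)c2O)c(O)c(Cc2c(O)c(C(=O)CCC)c(O)c(C)c2OC)c1O | target

## Step count and risks

Total: 17 steps. Longest linear sequence: 14 steps (steps 1–3, 5–10, 13–17).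

**Step 13 (key step).** The silyl ketene acetal may attack bromine instead of carbon (bromine transfer), or may add to the β-carbon and then lose bromide (net alkynylation) without closing the ring. The 2,4-disubstitution may slow the cycloaddition enough that the diene is protodesilylated first. The vinylogous acyl bromide of the cycloadduct may also be displaced by methanol or water before aromatisation.
Fallback: give up the cycloaddition and build ring A from 2 and 9, rejoining the route at 26. Methylation of 2 with one equivalent of MeI and K2CO3 at the non-chelated 4-OH gives 2,6-dihydroxy-4-methoxy-3-methylbenzaldehyde F1. Benzylation gives 2,6-bis(benzyloxy)-4-methoxy-3-methylbenzaldehyde F2. Aryllithium 10, generated from 9 as in step 7, adds to F2 to give the carbinol [2,6-bis(benzyloxy)-4-methoxy-3-methylphenyl](Ar*)methanol F3. Ionic hydrogenation as in step 6 gives the tris-aryl compound 1,3-bis(benzyloxy)-5-methoxy-4-methyl-2-(Ar*-methyl)benzene F4, which has one free position on each ring. Threefold butyrylation under the conditions of step 16 gives 26.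

**Step 8.** The benzylic bromide may be lost by self-alkylation, because the free positions of rings B and C attack the readily ionising CH2Br group. O-alkylation of the enolate is a lesser risk.
Fallback: from 9, stop step 7 at aldehyde 11 by omitting NaBH4. Knoevenagel condensation of 11 with 13 (piperidine, AcOH, toluene, water removal) gives methyl 2-(Ar*-methylidene)-3-oxopentanoate F5. Conjugate reduction with Hantzsch ester returns to 15.

**Step 15.** Hydrodebromination (methoxide acting as hydride donor) or no conversion at the di-ortho-substituted carbon may occur, along with base-induced condensation of the ketone at 110 °C.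
Fallback: from 24, Miyaura borylation (B2pin2, Pd(dppf)Cl2, KOAc, dioxane, 90 °C) gives the pinacol boronate 1-[4,6-bis(benzyloxy)-3-methyl-5-(Ar*-methyl)-2-(4,4,5,5-tetramethyl-1,3,2-dioxaborolan-2-yl)phenyl]butan-1-one F6. Oxidation with NaBO3·4H2O gives the phenol 1-[4,6-bis(benzyloxy)-2-hydroxy-3-methyl-5-(Ar*-methyl)phenyl]butan-1-one F7, the only free hydroxyl in the molecule. Methylation with MeI and K2CO3 returns to 25.

**Step 16.** The acid may cleave or migrate benzyl ethers. Ipso attack at a bridge carbon with loss of an arylmethyl cation would scramble the bridges. The second acylation at the more hindered site may stay incomplete.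
Fallback: from 25, Vilsmeier–Haack diformylation (POCl3, DMF, 0 °C → rt) gives the dialdehyde F8, with formyl groups at the free positions of rings B and C. Addition of n-PrMgBr at −78 °C, where the aldehydes react far faster than the di-ortho-substituted ring A ketone, gives the diol F9 with 1-hydroxybutyl groups at those positions. Dess–Martin oxidation returns to 26.

**Step 2.** Alkylation may occur at the wrong ortho hydroxyl or at the free ring carbon, giving regioisomer mixtures that would misplace the ring C OMe.
Fallback: from 2, exhaustive benzylation gives 2,4,6-tris(benzyloxy)-3-methylbenzaldehyde F10. Chelation-controlled mono-debenzylation with MgBr2·OEt2 should cleave first the ortho ether flanked by methyl and formyl, which is twisted out of the ring plane. This returns to 3.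

## Further compounds

F1 | step 13 | 2,6-dihydroxy-4-methoxy-3-methylbenzaldehyde | COc1cc(O)c(C=O)c(O)c1C
F2 | step 13 | 2,6-bis(benzyloxy)-4-methoxy-3-methylbenzaldehyde | COc1cc(OCc2ccccc2)c(C=O)c(OCc2ccccc2)c1C
F3 | step 13 | [2,6-bis(benzyloxy)-4-methoxy-3-methylphenyl](Ar*)methanol (racemic) | COc1cc(OCc2ccccc2)c(C(O)c2c(OCc3ccccc3)cc(OCc3ccccc3)c(Cc3c(OCc4ccccc4)cc(OCc4ccccc4)c(C)c3OC)c2OCc2ccccc2)c(OCc2ccccc2)c1C
F4 | step 13 | 1,3-bis(benzyloxy)-5-methoxy-4-methyl-2-(Ar*-methyl)benzene | COc1cc(OCc2ccccc2)c(Cc2c(OCc3ccccc3)cc(OCc3ccccc3)c(Cc3c(OCc4ccccc4)cc(OCc4ccccc4)c(C)c3OC)c2OCc2ccccc2)c(OCc2ccccc2)c1C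
F5 | step 8 | methyl 2-(Ar*-methylidene)-3-oxopentanoate (E/Z mixture) | CCC(=O)C(=Cc1c(OCc2ccccc2)cc(OCc2ccccc2)c(Cc2c(OCc3ccccc3)cc(OCc3ccccc3)c(C)c2OC)c1OCc1ccccc1)C(=O)OC
F6 | step 15 | 1-[4,6-bis(benzyloxy)-3-methyl-5-(Ar*-methyl)-2-(4,4,5,5-tetramethyl-1,3,2-dioxaborolan-2-yl)phenyl]butan-1-one | CCCC(=O)c1c(B2OC(C)(C)C(C)(C)O2)c(C)c(OCc2ccccc2)c(Cc2c(OCc3ccccc3)cc(OCc3ccccc3)c(Cc3c(OCc4ccccc4)cc(OCc4ccccc4)c(C)c3OC)c2OCc2ccccc2)c1OCc1ccccc1
F7 | step 15 | 1-[4,6-bis(benzyloxy)-2-hydroxy-3-methyl-5-(Ar*-methyl)phenyl]butan-1-one | CCCC(=O)c1c(O)c(C)c(OCc2ccccc2)c(Cc2c(OCc3ccccc3)cc(OCc3ccccc3)c(Cc3c(OCc4ccccc4)cc(OCc4ccccc4)c(C)c3OC)c2OCc2ccccc2)c1OCc1ccccc1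
F8 | step 16 | dialdehyde: 25 with formyl groups at the free positions of rings B and C | CCCC(=O)c1c(OC)c(C)c(OCc2ccccc2)c(Cc2c(OCc3ccccc3)c(C=O)c(OCc3ccccc3)c(Cc3c(OCc4ccccc4)c(C=O)c(OCc4ccccc4)c(C)c3OC)c2OCc2ccccc2)c1OCc1ccccc1
F9 | step 16 | diol: 25 with 1-hydroxybutyl groups at the free positions of rings B and C (diastereomer mixture) | CCCC(=O)c1c(OC)c(C)c(OCc2ccccc2)c(Cc2c(OCc3ccccc3)c(C(O)CCC)c(OCc3ccccc3)c(Cc3c(OCc4ccccc4)c(C(O)CCC)c(OCc4ccccc4)c(C)c3OC)c2OCc2ccccc2)c1OCc1ccccc1
F10 | step 2 | 2,4,6-tris(benzyloxy)-3-methylbenzaldehyde | Cc1c(OCc2ccccc2)cc(OCc2ccccc2)c(C=O)c1OCc1ccccc1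
A1 | alternative 1 | 5-(benzyloxy)-2-{[2,6-bis(benzyloxy)-4-methoxy-3-methylphenyl]methyl}-4-{[4,6-bis(benzyloxy)-2-methoxy-3-methylphenyl]methyl}-3-[(triisopropylsilyl)oxy]phenol | Oc1cc(OCc2ccccc2)c(Cc2c(OCc3ccccc3)cc(OCc3ccccc3)c(C)c2OC)c(O[Si](C(C)C)(C(C)C)C(C)C)c1Cc1c(OCc2ccccc2)c(C)c(OC)cc1OCc1ccccc1
A2 | alternative 1 | 3-(benzyloxy)-2-{[4,6-bis(benzyloxy)-2-methoxy-3-methylphenyl]methyl}cyclobut-2-en-1-one | O=C1CC(OCc2ccccc2)=C1Cc1c(OCc2ccccc2)cc(OCc2ccccc2)c(C)c1OC
A3 | alternative 1 | triisopropyl({3-[2,6-bis(benzyloxy)-4-methoxy-3-methylphenyl]prop-1-yn-1-yl}oxy)silane | CC(C)[Si](OC#CCc1c(OCc2ccccc2)c(C)c(OC)cc1OCc1ccccc1)(C(C)C)C(C)C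
A4 | alternative 2 | methyl 3-{[2,6-bis(benzyloxy)-4-methoxy-3-methylphenyl]methyl}-5-{[4,6-bis(benzyloxy)-2-methoxy-3-methylphenyl]methyl}-2,4,6-trihydroxybenzoate | COC(=O)c1c(O)c(Cc2c(OCc3ccccc3)c(C)c(OC)cc2OCc2ccccc2)c(O)c(Cc2c(OCc3ccccc3)cc(OCc3ccccc3)c(C)c2OC)c1O
A5 | alternative 2 | 5-[2,6-bis(benzyloxy)-4-methoxy-3-methylphenyl]-1-methoxy-1,3-bis(trimethylsilyloxy)penta-1,3-diene | COC(O[Si](C)(C)C)=CC(O[Si](C)(C)C)=CCc1c(OCc2ccccc2)c(C)c(OC)cc1OCc1ccccc1
A6 | alternative 2 | 2-{[4,6-bis(benzyloxy)-2-methoxy-3-methylphenyl]methyl}propanedioyl dichloride | O=C(Cl)C(Cc1c(OCc2ccccc2)cc(OCc2ccccc2)c(C)c1OC)C(Cl)=O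
A7 | alternative 3 | 5-(benzyloxy)-3-methoxy-2-methyl-4-[(2,4,6-tris(benzyloxy)-3-{[2,6-bis(benzyloxy)-4-methoxy-3-methylphenyl]methyl}phenyl)methyl]phenol | COc1c(C)c(O)cc(OCc2ccccc2)c1Cc1c(OCc2ccccc2)cc(OCc2ccccc2)c(Cc2c(OCc3ccccc3)c(C)c(OC)cc2OCc2ccccc2)c1OCc1ccccc1
A8 | alternative 3 | 3-(benzyloxy)-2-[(2,4,6-tris(benzyloxy)-3-{[2,6-bis(benzyloxy)-4-methoxy-3-methylphenyl]methyl}phenyl)methyl]cyclobut-2-en-1-one | O=C1CC(OCc2ccccc2)=C1Cc1c(OCc2ccccc2)cc(OCc2ccccc2)c(Cc2c(OCc3ccccc3)c(C)c(OC)cc2OCc2ccccc2)c1OCc1ccccc1
A9 | alternative 3 | 1-methoxyprop-1-yne | COC#CC
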